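## The problem

The target 27 is a linear C25 furanoterpenoid acid. It holds a 3-monosubstituted furan (ring A), two 2,4-disubstituted furans (rings B and C) and an (E)-2-methylacrylic acid on C2 of ring C. The rings are joined only by sp3 chains: (CH2)3 from C3 of ring A to C4 of ring B, and CH2–CH(CH3)–(CH2)3 from C2 of ring B to C4 of ring C.

The hard part is the 2,4-pattern, which is needed twice. Furans take bases and electrophiles next to oxygen and tend to give 2,5-products. All three rings are β-alkylfurans that no late C–H functionalisation could tell apart, yet ring A must keep both α-positions free while rings B and C each gain one α-substituent remote from the alkyl chain.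

The feature that opens a way out is that in rings B and C both C3 and C5 carry hydrogen, C4 carries the alkyl chain and C2 a carbon substituent. Atom for atom this is a cyclodehydrated 3-alkyne-1,2-diol: O1 and C5 are a primary CH2OH, C4 is a tertiary carbinol bearing the chain, C3 and C2 are the alkyne carbons, and the C2 substituent sits on the alkyne terminus. Such a diol is the adduct of a 1-alkyne and an α-oxygenated ketone, so the ring problem can be turned into a chain-joining problem.

The single stereocentre (S, methyl-bearing) lies one CH2 from C2 of ring B and three CH2 from C4 of ring C. Nothing in the molecule can control it, but it cannot epimerise either, so it can be bought and carried. The E-alkene is the thermodynamically favoured isomer and a stabilised ylide sets it.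

Furans do not survive ozone, peracids, singlet oxygen or strong acid, and the furylacrylic acid is a light-sensitive Michael acceptor. Oxidative cleavage must therefore come before the first furan, and the acid must appear last.

## Retrosynthesis

**Acid 27 to aldehyde 25.** The exocyclic C=C of the acrylic acid is cut (27 to ester 26 to aldehyde 25). Cutting here rather than carrying the acrylate through the route keeps an ester and a Michael acceptor out of every organolithium step. The forward reaction must be an E-selective olefination of a furfural-type aldehyde and a mild ester cleavage.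

**Aldehyde 25 to tetraol 23 (key disconnection).** The O1–C2 bonds of rings B and C are both cut and one water is added back across C3–C4 of each ring, via acetal 24. Both difficult rings vanish at once into two 3-alkyne-1,2-diol units in the acyclic tetraol 23. The neighbouring cuts, at the ring–chain σ-bonds, would keep the rings and leave the 2,4-problem unsolved. Tetraol 23 has no heteroaromatic regiochemistry left, and its two carbinol centres need no control because both become sp2. The forward step must be a twofold 5-endo-dig cyclodehydration that leaves ring A, the acetal and the stereocentre alone.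

**Tetraol 23 to iodide 18 and ynone 11.** After silylation (23 to 22), the C4–C5 bond of 22 is cut, between the carbinol carbon of the ring C unit and its (CH2)3 tether. This gives a primary alkyl nucleophile from iodide 18 and ynone 11. The neighbouring cut (alkyne–carbinol) would need a linchpin that is both a ketone and a terminal alkyne, that is, one that must be deprotonated beside its own electrophile. The chosen cut lets the iodide wait as a masked nucleophile. The forward step must be a 1,2-selective addition of a primary alkyl metal to an enolisable ynone.

**Iodide 18 to iodoalkyne 16 and ketone 8.** The C4–C5 bond of 18 is cut, between the carbinol and the alkyne (the later C4–C3 bond of ring B). This is the classical acetylide-plus-ketone union. It needs only that the acetylide is formed without touching the primary iodide.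

**Iodoalkyne 16 to (S)-citronellal 12.** The linchpin 16 is traced through alcohol 15 and enyne 13 to 12. The aldehyde carbon of 12 becomes the internal alkyne carbon (later C2 of ring B) by one-carbon homologation. The isopropylidene group is cleaved to give the primary carbon that later bonds to C4 of ring C. The stereocentre is bought with the correct configuration, and the only oxidative cleavage of the route takes place before any furan exists.

**Ketone 8 and ynone 11 to one C2 donor.** Both carbonyl partners come from Weinreb amide 6, which supplies C4, C5 and O1 of ring B (through 8) and of ring C (through 11). Ketone 8 is cut to bromide 5, which goes back through alcohol 4 to 3-bromofuran 1 and oxetane 2. Ynone 11 is cut to the acetal alkyne 9, whose acetal is the masked formyl group on C2 of ring C.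

## Roads not taken

**Alternative 1:** the obvious plan is to cut the ring–chain σ-bonds and buy the furans.
- Cut and forward key step: 4-bromofuran-2-carbaldehyde A1 would serve twice. 3-Allylfuran A2 (from 1) is hydroborated with 9-BBN and coupled with A1 (PdCl2(dppf), B-alkyl Suzuki–Miyaura) to aldehyde A3. A Wittig reaction with a secondary ylide gives trisubstituted alkene A4. Its terminal alkene is used for a second B-alkyl coupling with A1, and an enantioselective hydrogenation of the furyl-substituted alkene must then set the stereocentre.
- Why the chosen plan is better: this route makes the stereocentre by asymmetric reduction of an alkene that forms as an E/Z mixture, beside three reducible furans. It needs hydroboration in the presence of another alkene and of aldehydes that must be protected. It attaches the rings one at a time in a linear sequence. The chosen plan buys the stereocentre, encodes both 2,4-patterns in the connectivity of an acyclic precursor, and forms both rings together.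

**Alternative 2:** cut O1–C2 of ring B and the bond from C3 to C2 through a (Z)-2-en-4-yn-1-ol.
- Cut and forward key step: copper-catalysed carbomagnesiation of prop-2-yn-1-ol A5 with Grignard reagent 7 and iodination would give the (Z)-iodoallyl alcohol A6. Sonogashira coupling (Pd(PPh3)4, CuI) with alkyne A8 gives enynol A7, and 5-exo-dig cycloisomerisation closes ring B.
- Why the chosen plan is better: this mode always leaves a CH2 group on C2. It suits ring B but cannot make ring C, whose C2 bears an sp2 carbon, so ring C must be brought in preformed (as in A8) and the 2,4-problem returns for it. A8 also needs its stereocentre at the propargylic carbon, which citronellal does not provide without loss of a carbon. In the chosen plan one reaction type makes both rings in one step.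

**Alternative 3:** a biomimetic oxidation, cutting both C–O bonds of every furan back to a 1,3-diene and O2.
- Cut and forward key step: the tris-diene A9 (by enyne cross-metathesis with the second-generation Grubbs catalyst) would be photo-oxygenated (O2, rose bengal, light) to the tris-endoperoxide A10. Base-induced Kornblum–DeLaMare rearrangement and dehydration would give the three furans.
- Why the chosen plan is better: singlet oxygen destroys furans, so even ring A would have to be carried as a diene and all three rings would appear only at the end. Acyclic dienes from enyne metathesis form as E/Z mixtures, and the Z isomers and the many allylic C–H bonds divert the reaction to ene products. Three peroxide rings in one intermediate are also a handling problem. The gold-catalysed closure is redox-neutral, tolerates a finished furan and fixes the regiochemistry by connectivity.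

Key step: step 11

Assumption: the SMILES is read as the (S)-configured methyl-bearing carbon and the (E)-alkene (carboxyl trans to the furan); Weinreb amide 6, the O-silylated N-methoxy-N-methylamide of glycolic acid, is taken as a purchasable reagent.

## Steps

Step 1
Reactants: 1 3-bromofuran; 2 oxetane
Product: 4 3-(furan-3-yl)propan-1-ol, via furan-3-yllithium 3 (not isolated)
Conditions: n-BuLi, THF, −78 °C; then 2, BF3·OEt2, −78 °C; H2O
Reagents that add atoms: none
Why: Bromine–lithium exchange gives 3, which keeps its 3-position at −78 °C; BF3-promoted opening of oxetane by an organolithium is a standard three-carbon hydroxyalkylation and installs the (CH2)3 tether of ring A in one operation.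

Step 2
Reactants: 4 3-(furan-3-yl)propan-1-ol
Product: 5 3-(3-bromopropyl)furan
Conditions: CBr4, PPh3, CH2Cl2, 0 °C
Reagents that add atoms: carbon tetrabromide, BrC(Br)(Br)Br
Why: Appel bromination of a primary alcohol under neutral conditions, which the acid-sensitive furan tolerates.

Step 3
Reactants: 5 3-(3-bromopropyl)furan; 6 2-{[tert-butyl(dimethyl)silyl]oxy}-N-methoxy-N-methylacetamide
Product: 8 1-{[tert-butyl(dimethyl)silyl]oxy}-5-(furan-3-yl)pentan-2-one, via the Grignard reagent 7 (not isolated)
Conditions: Mg, THF, 40 °C; then 6, THF, 0 °C; aq. NH4Cl
Reagents that add atoms: none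
Why: Weinreb ketone synthesis: the Grignard reagent adds once to 6 because the magnesium chelate survives until work-up; the carbonyl carbon of 8 will become C4 of ring B and its CH2O group C5 and O1.

Step 4
Reactants: 9 3,3-diethoxyprop-1-yne; 6 2-{[tert-butyl(dimethyl)silyl]oxy}-N-methoxy-N-methylacetamide
Product: 11 1-{[tert-butyl(dimethyl)silyl]oxy}-5,5-diethoxypent-3-yn-2-one, via lithium acetylide 10 (not isolated)
Conditions: n-BuLi, THF, −78 °C; then 6, −78 to 0 °C; aq. NH4Cl
Reagents that add atoms: none
Why: Weinreb ketone synthesis with a lithium acetylide: single addition to 6 gives the ynone, in which the future O1, C5, C4, C3 and C2 of ring C are already joined and the acetal is the masked formyl group on C2.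

Step 5
Reactants: 12 (S)-citronellal [(3S)-3,7-dimethyloct-6-enal]
Product: 13 (4S)-4,8-dimethylnon-7-en-1-yne
Conditions: dimethyl (1-diazo-2-oxopropyl)phosphonate, K2CO3, MeOH, 0 °C to rt
Reagents that add atoms: dimethyl (1-diazo-2-oxopropyl)phosphonate, COP(=O)(OC)C(=[N+]=[N-])C(C)=O
Why: Seyferth–Gilbert homologation in the Ohira–Bestmann form converts the aldehyde into the terminal alkyne under mild base; the stereocentre is β to the aldehyde and cannot epimerise; the old aldehyde carbon will be C2 of ring B.

Step 6
Reactants: 13 (4S)-4,8-dimethylnon-7-en-1-yne
Product: 15 (4S)-4-methylhept-6-yn-1-ol, via aldehyde 14 (not isolated)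
Conditions: O3, CH2Cl2/MeOH, −78 °C (Sudan Red 7B end point); then NaBH4, −78 to 0 °C
Reagents that add atoms: ozone, [O-][O+]=O
Why: Ozonolysis with reductive work-up: ozone cleaves the electron-rich trisubstituted alkene much faster than it attacks a terminal alkyne, and NaBH4 reduces the ozonide to the primary alcohol; the step is placed before any furan is present.

Step 7
Reactants: 15 (4S)-4-methylhept-6-yn-1-ol
Product: 16 (4S)-7-iodo-4-methylhept-1-yne
Conditions: I2, PPh3, imidazole, CH2Cl2, 0 °C to rt
Reagents that add atoms: iodine, II
Why: Appel-type iodination of the primary alcohol under neutral conditions leaves the alkyne and the stereocentre alone; the iodide is the masked alkyl nucleophile for step 9.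

Step 8
Reactants: 16 (4S)-7-iodo-4-methylhept-1-yne; 8 1-{[tert-butyl(dimethyl)silyl]oxy}-5-(furan-3-yl)pentan-2-one
Product: 18 (4RS,8S)-4-({[tert-butyl(dimethyl)silyl]oxy}methyl)-1-(furan-3-yl)-11-iodo-8-methylundec-5-yn-4-ol, via lithium acetylide 17 (not isolated)
Conditions: LiN(i-Pr)2 (commercial solution), THF, −78 °C; then 8, −78 to −40 °C; aq. NH4Cl
Reagents that add atoms: none
Why: Alkynylation of a ketone: the amide base deprotonates the terminal alkyne without halogen–metal exchange at the primary iodide, and the acetylide adds 1,2 to 8; the new carbinol centre forms without control, which does not matter because it becomes sp2 C4 of ring B.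

Step 9
Reactants: 18 (4RS,8S)-4-({[tert-butyl(dimethyl)silyl]oxy}methyl)-1-(furan-3-yl)-11-iodo-8-methylundec-5-yn-4-ol; 11 1-{[tert-butyl(dimethyl)silyl]oxy}-5,5-diethoxypent-3-yn-2-one
Product: 22 (8S)-4,12-bis({[tert-butyl(dimethyl)silyl]oxy}methyl)-1,1-diethoxy-15-(furan-3-yl)-8-methylpentadeca-2,10-diyne-4,12-diol, via lithium alkoxide 19 (not isolated), via dilithio species 20 (not isolated), via organocerium species 21 (not isolated)
Conditions: MeLi (1 equiv), Et2O, −78 °C; t-BuLi (2 equiv), −78 °C; CeCl3 (THF slurry), −78 °C; then 11, −78 °C; aq. NH4Cl
Reagents that add atoms: none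
Why: After the hydroxyl is capped as its lithium alkoxide, lithium–iodine exchange with two equivalents of t-BuLi is fast and irreversible at −78 °C; transmetalation to cerium gives a weakly basic, oxophilic organocerium reagent that adds 1,2 to the enolisable ynone 11 and not in conjugate fashion; the second carbinol centre is again uncontrolled and becomes sp2 C4 of ring C.

Step 10
Reactants: 22 (8S)-4,12-bis({[tert-butyl(dimethyl)silyl]oxy}methyl)-1,1-diethoxy-15-(furan-3-yl)-8-methylpentadeca-2,10-diyne-4,12-diol
Product: 23 (8S)-1,1-diethoxy-15-(furan-3-yl)-4,12-bis(hydroxymethyl)-8-methylpentadeca-2,10-diyne-4,12-diol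
Conditions: Bu4NF, AcOH, THF, 0 °C to rt
Reagents that add atoms: none
Why: Fluoride cleaves both primary silyl ethers; buffering with acetic acid prevents base-induced retro-alkynylation of the tertiary propargylic alkoxides and leaves the acetal untouched.

Step 11
Reactants: 23 (8S)-1,1-diethoxy-15-(furan-3-yl)-4,12-bis(hydroxymethyl)-8-methylpentadeca-2,10-diyne-4,12-diol
Product: 25 4-[(4S)-5-{4-[3-(furan-3-yl)propyl]furan-2-yl}-4-methylpentyl]furan-2-carbaldehyde, via trifuran acetal 24 (not isolated)
Conditions: (Ph3P)AuCl (2 mol%), AgOSO2CF3 (2 mol%), THF, 4 Å molecular sieves, 0 °C to rt; then PPTS, acetone/H2O, rt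
Reagents that add atoms: water, O
Why: The cationic monovalent gold species Ph3PAu+ binds each alkyne, the neighbouring primary hydroxyl adds anti to gold at the distal alkyne carbon, and protodeauration gives a 3-hydroxy-2,3-dihydrofuran that loses its tertiary hydroxyl as water to become aromatic. The closest known reaction type is the gold- or silver-catalysed dehydrative cyclisation of a single 3-alkyne-1,2-diol to a furan, used here at two sites of one molecule. Ring B closes 5-endo-dig by O1–C2 bond formation and ring C closes in the same 5-endo-dig mode. No stereocentre is formed: the two carbinol centres of 23 become C4 of rings B and C, so all four diastereomers of 23 should give the single product 24, and the methyl-bearing stereocentre is separated from the reacting atoms by sp3 carbons and is not touched. The step needs the 2,4- and not the 2,5- or 2,3-pattern, and connectivity fixes this, since only the primary hydroxyl can reach the alkyne through a five-membered transition state and it can only attack the carbon that bears the future C2 substituent. It also needs chemoselectivity over Meyer–Schuster rearrangement of the tertiary propargylic alcohols and over ionisation of the acetal; the intramolecular O–H addition is fast under neutral conditions and the sieves keep the acetal intact until PPTS and water are added. The two reacting sites are five sp3 carbons apart and should behave independently, and the finished ring A has no short tether to either alkyne. Aqueous PPTS then hydrolyses the furfural-type acetal, the most labile acetal class, without harming the alkylfurans.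

Step 12
Reactants: 25 4-[(4S)-5-{4-[3-(furan-3-yl)propyl]furan-2-yl}-4-methylpentyl]furan-2-carbaldehyde
Product: 26 ethyl (2E)-3-{4-[(4S)-5-{4-[3-(furan-3-yl)propyl]furan-2-yl}-4-methylpentyl]furan-2-yl}-2-methylprop-2-enoate
Conditions: Ph3P=C(CH3)CO2Et, CH2Cl2, rt
Reagents that add atoms: ethyl 2-(triphenyl-λ5-phosphanylidene)propanoate, CCOC(=O)C(C)=P(c1ccccc1)(c1ccccc1)c1ccccc1
Why: Wittig reaction of a furfural-type aldehyde with a stabilised α-methyl ylide, which places the ester trans to the furan and should give the E trisubstituted alkene; the neutral conditions spare all three furans.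

Step 13
Reactants: 26 ethyl (2E)-3-{4-[(4S)-5-{4-[3-(furan-3-yl)propyl]furan-2-yl}-4-methylpentyl]furan-2-yl}-2-methylprop-2-enoate
Product: 27 (2E)-3-{4-[(4S)-5-{4-[3-(furan-3-yl)propyl]furan-2-yl}-4-methylpentyl]furan-2-yl}-2-methylprop-2-enoic acid
Conditions: LiOH·H2O, THF/MeOH/H2O, rt; then 1 M HCl to pH 4, 0 °C
Reagents that add atoms: lithium hydroxide, [Li+].[OH-]
Why: Saponification of the ethyl ester; furans, alkene geometry and stereocentre are inert to aqueous hydroxide, and brief cold acidification liberates the acid without acid damage to the alkylfurans.

## Compound list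

1 | 3-bromofuran | Brc1ccoc1 | starting material
2 | oxetane | C1COC1 | starting material
3 | furan-3-yllithium | [Li]c1ccoc1 | intermediate
4 | 3-(furan-3-yl)propan-1-ol | OCCCc1ccoc1 | intermediate
5 | 3-(3-bromopropyl)furan | BrCCCc1ccoc1 | intermediate
6 | 2-{[tert-butyl(dimethyl)silyl]oxy}-N-methoxy-N-methylacetamide | CON(C)C(=O)CO[Si](C)(C)C(C)(C)C | starting material
7 | [3-(furan-3-yl)propyl]magnesium bromide | Br[Mg]CCCc1ccoc1 | intermediate
8 | 1-{[tert-butyl(dimethyl)silyl]oxy}-5-(furan-3-yl)pentan-2-one | CC(C)(C)[Si](C)(C)OCC(=O)CCCc1ccoc1 | intermediate
9 | 3,3-diethoxyprop-1-yne | CCOC(OCC)C#C | starting material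
10 | (3,3-diethoxyprop-1-yn-1-yl)lithium | [Li]C#CC(OCC)OCC | intermediate
11 | 1-{[tert-butyl(dimethyl)silyl]oxy}-5,5-diethoxypent-3-yn-2-one | CCOC(OCC)C#CC(=O)CO[Si](C)(C)C(C)(C)C | intermediate
12 | (S)-citronellal, (3S)-3,7-dimethyloct-6-enal | C[C@@H](CCC=C(C)C)CC=O | starting material
13 | (4S)-4,8-dimethylnon-7-en-1-yne | C[C@@H](CCC=C(C)C)CC#C | intermediate
14 | (4S)-4-methylhept-6-ynal | C[C@@H](CCC=O)CC#C | intermediate
15 | (4S)-4-methylhept-6-yn-1-ol | C[C@@H](CCCO)CC#C | intermediate
16 | (4S)-7-iodo-4-methylhept-1-yne | C[C@@H](CCCI)CC#C | intermediate
17 | [(4S)-7-iodo-4-methylhept-1-yn-1-yl]lithium | C[C@@H](CCCI)CC#C[Li] | intermediate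
18 | (4RS,8S)-4-({[tert-butyl(dimethyl)silyl]oxy}methyl)-1-(furan-3-yl)-11-iodo-8-methylundec-5-yn-4-ol | C[C@@H](CCCI)CC#CC(O)(CO[Si](C)(C)C(C)(C)C)CCCc1ccoc1 | intermediate
19 | lithium alkoxide of 18 | C[C@@H](CCCI)CC#CC(O[Li])(CO[Si](C)(C)C(C)(C)C)CCCc1ccoc1 | intermediate
20 | dilithio species, the 11-lithio derivative of alkoxide 19 | C[C@@H](CCC[Li])CC#CC(O[Li])(CO[Si](C)(C)C(C)(C)C)CCCc1ccoc1 | intermediate
21 | organocerium species, the 11-(dichlorocerio) derivative of alkoxide 19 | C[C@@H](CCC[Ce](Cl)Cl)CC#CC(O[Li])(CO[Si](C)(C)C(C)(C)C)CCCc1ccoc1 | intermediate
22 | (8S)-4,12-bis({[tert-butyl(dimethyl)silyl]oxy}methyl)-1,1-diethoxy-15-(furan-3-yl)-8-methylpentadeca-2,10-diyne-4,12-diol (mixture at C4 and C12) | C[C@@H](CCCC(O)(CO[Si](C)(C)C(C)(C)C)C#CC(OCC)OCC)CC#CC(O)(CO[Si](C)(C)C(C)(C)C)CCCc1ccoc1 | intermediate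
23 | (8S)-1,1-diethoxy-15-(furan-3-yl)-4,12-bis(hydroxymethyl)-8-methylpentadeca-2,10-diyne-4,12-diol (mixture at C4 and C12) | C[C@@H](CCCC(O)(CO)C#CC(OCC)OCC)CC#CC(O)(CO)CCCc1ccoc1 | intermediate
24 | 2-(diethoxymethyl)-4-[(4S)-5-{4-[3-(furan-3-yl)propyl]furan-2-yl}-4-methylpentyl]furan | CCOC(OCC)c1cc(CCC[C@H](C)Cc2cc(CCCc3ccoc3)co2)co1 | intermediate
25 | 4-[(4S)-5-{4-[3-(furan-3-yl)propyl]furan-2-yl}-4-methylpentyl]furan-2-carbaldehyde | O=Cc1cc(CCC[C@H](C)Cc2cc(CCCc3ccoc3)co2)co1 | intermediate
26 | ethyl (2E)-3-{4-[(4S)-5-{4-[3-(furan-3-yl)propyl]furan-2-yl}-4-methylpentyl]furan-2-yl}-2-methylprop-2-enoate | C/C(=C\c1cc(CCC[C@H](C)Cc2cc(CCCc3ccoc3)co2)co1)C(=O)OCC | intermediate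
27 | (2E)-3-{4-[(4S)-5-{4-[3-(furan-3-yl)propyl]furan-2-yl}-4-methylpentyl]furan-2-yl}-2-methylprop-2-enoic acid | C/C(=C\c1cc(CCC[C@H](C)Cc2cc(CCCc3ccoc3)co2)co1)C(=O)O | target

## Step count and least certain steps

Total: 13 steps. Longest linear sequence: 9 steps (steps 5 to 13 from 12; the sequence of steps 1 to 3 and 8 to 13 from 1 is equally long).

**Step 11 (key step).** The most likely failure is loss of chemoselectivity at the ring C site: the tertiary propargylic alcohol next to the acetal-bearing alkyne may ionise or undergo Meyer–Schuster rearrangement, or the second cyclisation may stall after the first. The fallback replaces π-acid catalysis by a stoichiometric electrophile. It sets out from 23: treatment with I2 and NaHCO3 in MeCN should give, by iodocyclisation and dehydration, the bis(3-iodofuran) F1. Twofold iodine–lithium exchange with n-BuLi at −78 °C and protonation with methanol removes both iodine atoms and comes back to the route at 24, which is hydrolysed to 25 as in step 11.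

**Step 9.** The organometallic may be lost by proton transfer, either by enolisation of ynone 11 at its silyloxymethylene group or by premature quench of the alkyllithium, or it may add in conjugate fashion. The fallback separates the two bond formations. It sets out from 18: the dilithio species 20 is made as before and is added to Weinreb amide 6, which cannot enolise or accept conjugate addition, to give the keto alcohol F2. Addition of an excess of lithium acetylide 10 to this saturated ketone comes back to the route at 22.

**Step 8.** The amide base may attack the primary iodide (elimination), or the acetylide may enolise ketone 8 instead of adding. The fallback changes the order of events. It sets out from 15: its dianion (two equivalents of n-BuLi) is added to 8 to give the diol F3, and selective Appel iodination of the primary hydroxyl (I2, PPh3, imidazole) comes back to the route at 18.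

**Step 6.** Over-oxidation is the risk, with ozone attacking the terminal alkyne once the alkene is consumed. The fallback avoids ozone. It sets out from 13: m-CPBA epoxidises only the trisubstituted alkene to give the epoxide F4. Cleavage with H5IO6 in aqueous THF gives aldehyde 14, and NaBH4 reduction comes back to the route at 15.

**Step 1.** Furan-3-yllithium may isomerise to the 2-lithio isomer if the oxetane opening is slow and the mixture warms, which would give the wrong ring A regioisomer. The fallback makes the bond by cross-coupling. It sets out from 1: commercial tert-butyl(dimethyl)(prop-2-en-1-yloxy)silane is hydroborated with 9-BBN to the B-alkyl borane F5. This is coupled with 1 (PdCl2(dppf), K3PO4, aqueous DMF/THF) to the silyl ether F6, and Bu4NF comes back to the route at 4.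

## Further compounds

F1 | step 11 | 2-(diethoxymethyl)-3-iodo-4-[(4S)-5-{4-[3-(furan-3-yl)propyl]-3-iodofuran-2-yl}-4-methylpentyl]furan | CCOC(OCC)c1occ(CCC[C@H](C)Cc2occ(CCCc3ccoc3)c2I)c1I
F2 | step 9 | (6S)-1-{[tert-butyl(dimethyl)silyl]oxy}-10-({[tert-butyl(dimethyl)silyl]oxy}methyl)-13-(furan-3-yl)-10-hydroxy-6-methyltridec-8-yn-2-one | C[C@@H](CCCC(=O)CO[Si](C)(C)C(C)(C)C)CC#CC(O)(CO[Si](C)(C)C(C)(C)C)CCCc1ccoc1
F3 | step 8 | (8S)-4-({[tert-butyl(dimethyl)silyl]oxy}methyl)-1-(furan-3-yl)-8-methylundec-5-yne-4,11-diol | C[C@@H](CCCO)CC#CC(O)(CO[Si](C)(C)C(C)(C)C)CCCc1ccoc1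
F4 | step 6 | 2,2-dimethyl-3-[(3S)-3-methylhex-5-yn-1-yl]oxirane | C[C@@H](CCC1OC1(C)C)CC#C
F5 | step 1 | 9-(3-{[tert-butyl(dimethyl)silyl]oxy}propyl)-9-borabicyclo[3.3.1]nonane | CC(C)(C)[Si](C)(C)OCCCB1C2CCCC1CCC2
F6 | step 1 | tert-butyl[3-(furan-3-yl)propoxy]dimethylsilane | CC(C)(C)[Si](C)(C)OCCCc1ccoc1
A1 | alternative 1 | 4-bromofuran-2-carbaldehyde | O=Cc1cc(Br)co1
A2 | alternative 1 | 3-(prop-2-en-1-yl)furan | C=CCc1ccoc1
A3 | alternative 1 | 4-[3-(furan-3-yl)propyl]furan-2-carbaldehyde | O=Cc1cc(CCCc2ccoc2)co1
A4 | alternative 1 | 4-[3-(furan-3-yl)propyl]-2-[(1E)-2-methylpenta-1,4-dien-1-yl]furan | C=CC/C(C)=C/c1cc(CCCc2ccoc2)co1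
A5 | alternative 2 | prop-2-yn-1-ol | C#CCO
A6 | alternative 2 | (2Z)-2-[3-(furan-3-yl)propyl]-3-iodoprop-2-en-1-ol | OC/C(CCCc1ccoc1)=C\I
A7 | alternative 2 | (2Z,6S)-9-[5-(diethoxymethyl)furan-3-yl]-2-[3-(furan-3-yl)propyl]-6-methylnon-2-en-4-yn-1-ol | OC/C(CCCc1ccoc1)=C\C#C[C@@H](C)CCCc1coc(C(OCC)OCC)c1
A8 | alternative 2 | 2-(diethoxymethyl)-4-[(4S)-4-methylhex-5-yn-1-yl]furan | C#C[C@@H](C)CCCc1coc(C(OCC)OCC)c1
A9 | alternative 3 | (8E,11S,16E)-18,18-diethoxy-11-methyl-3,7,15-trimethylideneoctadeca-1,8,16-triene | C=CC(=C)CCCC(=C)/C=C/C[C@@H](C)CCCC(=C)/C=C/C(OCC)OCC
A10 | alternative 3 | 4-{3-[6-{(2S)-5-[6-(diethoxymethyl)-3,6-dihydro-1,2-dioxin-4-yl]-2-methylpentyl}-3,6-dihydro-1,2-dioxin-4-yl]propyl}-3,6-dihydro-1,2-dioxine | C1(CCCC2=CC(C[C@@H](C)CCCC3=CC(C(OCC)OCC)OOC3)OOC2)=CCOOC1
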